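## Retrosynthetic overview

1. The target comes from a fully protected 19-membered macrolactam by C7 carbamoylation and one acid deprotection. The macrocycle is the last ring formed, closed by intramolecular copper-catalysed N-arylation of a primary dienamide by an aryl bromide.
2. The seco compound is cut at C7–C8: a chelation-controlled addition of an East alkenylzinc (from a C8–C9 methyl alkyne) to a West α-methoxy aldehyde (C1–C7, Z,E-dienoate).
3. The East fragment comes from a symmetric 1,3-dibromo-2,5-bis(MOM-oxy)benzene (one bromine becomes C–Li, the other later C–N) and a cis-α-methyl-γ-lactone. C15 is set by CBS reduction, C10 by alkynylalane opening of an epoxide.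
4. The key step is a Sharpless desymmetrisation of achiral (2E,5E)-hepta-2,5-dien-4-ol, which sets C10, C11 and C12 at once. The second arm is relayed through methacrylate ring-closing metathesis and hydrogenation to set C14.
5. Ring order: oxirane, then butenolide/lactone (temporary), then dioxolane (protecting group), with a dihydropyranone (temporary, fixes 4Z) in the West fragment, and the macrolactam last.

Assumption: atoms carry ansamycin numbers (C1 amide carbonyl to C15 benzylic carbon, C16–C21 arene); the (R,R)-Trost ligand is taken to give (S)-21, and its enantiomer is used if the sense proves opposite.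

## Route

Step 1
Reactants: 1 4-hydroxybenzaldehyde
Product: 2 3,5-dibromo-4-hydroxybenzaldehyde
Conditions: Br2 (2.1 equiv), AcOH, rt
Reagents that add atoms: bromine BrBr
Why: Electrophilic aromatic bromination, in which the phenol directs both bromines ortho because the para position is blocked by the formyl group.

Step 2
Reactants: 2 3,5-dibromo-4-hydroxybenzaldehyde
Product: 4 2,6-dibromobenzene-1,4-diol, via 3,5-dibromo-4-hydroxyphenyl formate 3 (not isolated)
Conditions: 30% aq H2O2, NaOH, H2O/THF, 0 °C → rt; Na2S2O4 wash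
Reagents that add atoms: hydrogen peroxide OO
Why: Dakin oxidation, in which hydroperoxide adds to the para-hydroxybenzaldehyde, the aryl group migrates to oxygen and the aryl formate is saponified in the same pot.

Step 3
Reactants: 4 2,6-dibromobenzene-1,4-diol
Product: 5 1,3-dibromo-2,5-bis(methoxymethoxy)benzene
Conditions: NaH (2.4 equiv), MOMCl (2.4 equiv), DMF, 0 °C → rt
Reagents that add atoms: chloromethyl methyl ether COCCl
Why: Williamson etherification of both phenoxides gives a symmetric arene with two equivalent bromines and an OMOM group that stabilises the ortho-aryllithium.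

Step 4
Reactants: 6 (E)-1-bromoprop-1-ene; 7 (E)-but-2-enal
Product: 9 (2E,5E)-hepta-2,5-dien-4-ol, via (E)-prop-1-enyllithium 8 (not isolated)
Conditions: 6, t-BuLi (2.0 equiv), Et2O, −78 °C; then 7, −78 → 0 °C; H2O
Reagents that add atoms: none
Why: Bromine–lithium exchange with retention of alkene geometry followed by 1,2-addition to the enal gives the achiral bis-allylic alcohol with two enantiotopic propenyl arms.

Step 5
Reactants: 9 (2E,5E)-hepta-2,5-dien-4-ol
Product: 10 (1S,2E)-1-[(2S,3S)-3-methyloxiran-2-yl]but-2-en-1-ol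
Conditions: Ti(OiPr)4 (10 mol%), L-(+)-diisopropyl tartrate (13 mol%), t-BuOOH (1.3 equiv), 4 Å molecular sieves, CH2Cl2, −25 °C
Reagents that add atoms: tert-butyl hydroperoxide CC(C)(C)OO
Why: Sharpless asymmetric epoxidation used as a desymmetrisation, in which the L-(+)-tartrate catalyst selects one enantiotopic arm and one of its faces (erythro-selective, as in kinetic resolution) to set C10, C11 and C12 in one step, while the minor enantiomer is removed faster by a second epoxidation and so raises the ee.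

Step 6
Reactants: 10 (1S,2E)-1-[(2S,3S)-3-methyloxiran-2-yl]but-2-en-1-ol
Product: 11 (1S,2E)-1-[(2R,3S)-3-methyloxiran-2-yl]but-2-en-1-yl 2-methylprop-2-enoate
Conditions: methacryloyl chloride, Et3N, DMAP (cat.), CH2Cl2, 0 °C
Reagents that add atoms: methacryloyl chloride CC(=C)C(Cl)=O
Why: Acylation of the secondary allylic alcohol without touching a stereocentre (the oxirane descriptor changes only through CIP priorities).

Step 7
Reactants: 11 (1S,2E)-1-[(2R,3S)-3-methyloxiran-2-yl]but-2-en-1-yl 2-methylprop-2-enoate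
Product: 12 (5S)-3-methyl-5-[(2R,3S)-3-methyloxiran-2-yl]furan-2(5H)-one
Conditions: second-generation Grubbs catalyst RuCl2(=CHPh)(H2IMes)(PCy3) (5 mol%), CH2Cl2 (0.01 M), 40 °C
Reagents that add atoms: none
Why: Ring-closing metathesis of the remaining propenyl arm with the methacrylate gives the α-methylbutenolide with loss of propene, so the second arm becomes C13 and the acyl group supplies C14, its methyl and C15.

Step 8
Reactants: 12 (5S)-3-methyl-5-[(2R,3S)-3-methyloxiran-2-yl]furan-2(5H)-one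
Product: 13 (3S,5S)-3-methyl-5-[(2R,3S)-3-methyloxiran-2-yl]oxolan-2-one
Conditions: H2 (1 atm), Rh/Al2O3 (5 wt% Rh), EtOAc, rt
Reagents that add atoms: none
Why: Heterogeneous syn-hydrogenation from the butenolide face opposite the C5 oxiranyl group gives the cis-2,4-disubstituted lactone, which sets C14 from C12.

Step 9
Reactants: 5 1,3-dibromo-2,5-bis(methoxymethoxy)benzene; 13 (3S,5S)-3-methyl-5-[(2R,3S)-3-methyloxiran-2-yl]oxolan-2-one
Product: 15 (2S,4S)-1-[3-bromo-2,5-bis(methoxymethoxy)phenyl]-4-hydroxy-2-methyl-4-[(2S,3S)-3-methyloxiran-2-yl]butan-1-one, via [3-bromo-2,5-bis(methoxymethoxy)phenyl]lithium 14 (not isolated)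
Conditions: 5, n-BuLi (1.0 equiv), THF, −78 °C; then 13, −78 °C; H2O
Reagents that add atoms: none
Why: Mono bromine–lithium exchange on the symmetric dibromide (either bromine gives the same aryllithium) and acyl substitution on the lactone, which stops at the ketone stage because the lithium hemiketal is stable at −78 °C.

Step 10
Reactants: 15 (2S,4S)-1-[3-bromo-2,5-bis(methoxymethoxy)phenyl]-4-hydroxy-2-methyl-4-[(2S,3S)-3-methyloxiran-2-yl]butan-1-one
Product: 16 (1R,2S,4S)-1-[3-bromo-2,5-bis(methoxymethoxy)phenyl]-2-methyl-4-[(2S,3S)-3-methyloxiran-2-yl]butane-1,4-diol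
Conditions: 2-methyl-CBS-oxazaborolidine (0.3 equiv, enantiomer chosen for the C15 configuration of 16), BH3·SMe2 (2.5 equiv), THF, −30 °C; MeOH, aqueous work-up
Reagents that add atoms: none
Why: Corey–Bakshi–Shibata reduction, in which the aryl group acts as the large substituent and the chosen catalyst enantiomer gives the (R)-benzylic alcohol at C15, catalyst control overriding the weak Felkin–Anh bias of the α-methyl centre.

Step 11
Reactants: 16 (1R,2S,4S)-1-[3-bromo-2,5-bis(methoxymethoxy)phenyl]-2-methyl-4-[(2S,3S)-3-methyloxiran-2-yl]butane-1,4-diol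
Product: 17 (1R,2S,4S,5R,6S)-1-[3-bromo-2,5-bis(methoxymethoxy)phenyl]-2,6-dimethylnon-7-yne-1,4,5-triol
Conditions: prop-1-ynyllithium and Et2AlCl (4 equiv each), toluene, 0 °C; then 16, 0 °C → rt; aq KNaC4H4O6 (potassium sodium tartrate) work-up
Reagents that add atoms: prop-1-yn-1-yllithium CC#C[Li]
Why: Hydroxyl-directed opening of the 2,3-epoxy alcohol by the alkynylalane at the distal carbon (C10) with inversion gives the 10,11-syn and 11,12-anti array and installs C8–C9 as a methyl-capped alkyne.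

Step 12
Reactants: 17 (1R,2S,4S,5R,6S)-1-[3-bromo-2,5-bis(methoxymethoxy)phenyl]-2,6-dimethylnon-7-yne-1,4,5-triol
Product: 18 (1R,2S)-1-[3-bromo-2,5-bis(methoxymethoxy)phenyl]-3-{(4S,5R)-2,2-dimethyl-5-[(2S)-pent-3-yn-2-yl]-1,3-dioxolan-4-yl}-2-methylpropan-1-ol
Conditions: 2,2-dimethoxypropane, PPTS (cat.), CH2Cl2, rt
Reagents that add atoms: 2,2-dimethoxypropane COC(C)(C)OC
Why: Acid-catalysed transketalisation is selective for the vicinal C11/C12 diol (five-membered dioxolane) and leaves the benzylic C15 hydroxyl free.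

Step 13
Reactants: 18 (1R,2S)-1-[3-bromo-2,5-bis(methoxymethoxy)phenyl]-3-{(4S,5R)-2,2-dimethyl-5-[(2S)-pent-3-yn-2-yl]-1,3-dioxolan-4-yl}-2-methylpropan-1-ol
Product: 19 1-bromo-3-[(1R,2S)-3-{(4S,5R)-2,2-dimethyl-5-[(2S)-pent-3-yn-2-yl]-1,3-dioxolan-4-yl}-1-methoxy-2-methylpropyl]-2,5-bis(methoxymethoxy)benzene
Conditions: NaH, MeI, THF/DMF, 0 °C → rt
Reagents that add atoms: iodomethane CI
Why: Williamson O-methylation of the only free hydroxyl installs the C15 methyl ether with retention.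

Step 14
Reactants: 20 2-vinyloxirane (racemic)
Product: 21 (2S)-2-methoxybut-3-en-1-ol
Conditions: Pd2(dba)3·CHCl3 (1 mol%), (R,R)-DACH-phenyl Trost ligand (3 mol%), Et3B (1 mol%), MeOH (1.1 equiv), CH2Cl2, rt
Reagents that add atoms: methanol CO
Why: Palladium-catalysed dynamic kinetic asymmetric allylic etherification, in which the racemic vinyl epoxide gives interconverting π-allylpalladium alkoxides and the borate-bound methoxide is delivered to the internal carbon under ligand control, setting C6.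

Step 15
Reactants: 21 (2S)-2-methoxybut-3-en-1-ol
Product: 22 (2S)-2-methoxybut-3-en-1-yl prop-2-enoate
Conditions: acryloyl chloride, Et3N, CH2Cl2, −20 → 0 °C
Reagents that add atoms: acryloyl chloride C=CC(Cl)=O
Why: Acylation of the primary alcohol.

Step 16
Reactants: 22 (2S)-2-methoxybut-3-en-1-yl prop-2-enoate
Product: 23 (5S)-5-methoxy-5,6-dihydro-2H-pyran-2-one
Conditions: second-generation Grubbs catalyst RuCl2(=CHPh)(H2IMes)(PCy3) (3 mol%), CH2Cl2 (5 mM), 40 °C
Reagents that add atoms: none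
Why: Ring-closing metathesis to the six-membered unsaturated lactone locks the future C4=C5 bond in the Z geometry.

Step 17
Reactants: 23 (5S)-5-methoxy-5,6-dihydro-2H-pyran-2-one
Product: 24 (5S)-5-methoxy-5,6-dihydro-2H-pyran-2-ol (anomeric mixture)
Conditions: i-Bu2AlH (1.1 equiv), CH2Cl2, −78 °C; aq KNaC4H4O6 (potassium sodium tartrate) work-up
Reagents that add atoms: none
Why: Partial reduction of the lactone gives the lactol, a masked (Z)-enal.

Step 18
Reactants: 24 (5S)-5-methoxy-5,6-dihydro-2H-pyran-2-ol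
Product: 25 ethyl (2E,4Z,6S)-7-hydroxy-6-methoxy-2-methylhepta-2,4-dienoate
Conditions: Ph3P=C(Me)CO2Et (1.5 equiv), benzene, rt → 45 °C
Reagents that add atoms: ethyl 2-(triphenyl-λ5-phosphanylidene)propanoate CCOC(=O)C(C)=P(c1ccccc1)(c1ccccc1)c1ccccc1
Why: Wittig olefination of the ring-opened (Z)-enal with the stabilised ylide gives the E trisubstituted C2=C3 bond while the ring-derived Z C4=C5 bond is kept.

Step 19
Reactants: 25 ethyl (2E,4Z,6S)-7-hydroxy-6-methoxy-2-methylhepta-2,4-dienoate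
Product: 26 ethyl (2E,4Z,6S)-6-methoxy-2-methyl-7-oxohepta-2,4-dienoate
Conditions: Dess–Martin periodinane, CH2Cl2, 0 °C → rt; used at once
Reagents that add atoms: none
Why: Dess–Martin oxidation gives the α-methoxy aldehyde under neutral, non-epimerising conditions.

Step 20
Reactants: 19 1-bromo-3-[(1R,2S)-3-{(4S,5R)-2,2-dimethyl-5-[(2S)-pent-3-yn-2-yl]-1,3-dioxolan-4-yl}-1-methoxy-2-methylpropyl]-2,5-bis(methoxymethoxy)benzene; 26 ethyl (2E,4Z,6S)-6-methoxy-2-methyl-7-oxohepta-2,4-dienoate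
Product: 29 ethyl (2E,4Z,6S,7S,8E,10S)-10-{(4R,5S)-5-[(2S,3R)-3-[3-bromo-2,5-bis(methoxymethoxy)phenyl]-3-methoxy-2-methylpropyl]-2,2-dimethyl-1,3-dioxolan-4-yl}-7-hydroxy-6-methoxy-2,8-dimethylundeca-2,4,8-trienoate, via C8-alkenylzirconocene chloride 27 (not isolated), via C8-alkenyl(methyl)zinc 28 (not isolated)
Conditions: 19, Cp2Zr(H)Cl (1.4 equiv), THF, 45 °C; solvent exchange to toluene; Me2Zn, −65 °C; then 26 (1.5 equiv), −65 → 0 °C
Reagents that add atoms: none
Why: Wipf hydrozirconation–zinc transmetalation–aldehyde addition, in which syn Zr–H addition places zirconium on the less hindered methyl-bearing alkyne carbon (E trisubstituted alkene) and the alkenylzinc adds to the zinc chelate of the α-methoxy aldehyde (Cram chelate model) to give the 6,7-syn alcohol, setting C7.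

Step 21
Reactants: 29 ethyl (2E,4Z,6S,7S,8E,10S)-10-{(4R,5S)-5-[(2S,3R)-3-[3-bromo-2,5-bis(methoxymethoxy)phenyl]-3-methoxy-2-methylpropyl]-2,2-dimethyl-1,3-dioxolan-4-yl}-7-hydroxy-6-methoxy-2,8-dimethylundeca-2,4,8-trienoate
Product: 30 (2E,4Z,6S,7S,8E,10S)-10-{(4R,5S)-5-[(2S,3R)-3-[3-bromo-2,5-bis(methoxymethoxy)phenyl]-3-methoxy-2-methylpropyl]-2,2-dimethyl-1,3-dioxolan-4-yl}-7-hydroxy-6-methoxy-2,8-dimethylundeca-2,4,8-trienamide
Conditions: AlMe3 and NH4Cl (5 equiv each), toluene, 0 → 50 °C; aq KNaC4H4O6 (potassium sodium tartrate) work-up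
Reagents that add atoms: ammonium chloride [NH4+].[Cl-]
Why: Weinreb aminolysis, in which the aluminium amide made in the flask converts the dienoate directly into the primary amide without touching the alkene geometries.

Step 22
Reactants: 30 (2E,4Z,6S,7S,8E,10S)-10-{(4R,5S)-5-[(2S,3R)-3-[3-bromo-2,5-bis(methoxymethoxy)phenyl]-3-methoxy-2-methylpropyl]-2,2-dimethyl-1,3-dioxolan-4-yl}-7-hydroxy-6-methoxy-2,8-dimethylundeca-2,4,8-trienamide
Product: 31 7-O-decarbamoyl-18,21-di-O-(methoxymethyl)-11,12-O-isopropylidene derivative of 34 (19-membered macrolactam with free C7 hydroxyl)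
Conditions: CuI (30 mol%), N,N′-dimethylethane-1,2-diamine (60 mol%), K2CO3 (3 equiv), toluene (3 mM), 105 °C
Reagents that add atoms: none
Why: Intramolecular Goldberg (Ullmann-type) N-arylation of the primary amide by the aryl bromide closes the 19-membered macrolactam, and the secondary alcohol does not compete under these conditions.

Step 23
Reactants: 31 7-O-decarbamoyl-18,21-di-O-(methoxymethyl)-11,12-O-isopropylidene derivative of 34
Product: 33 18,21-di-O-(methoxymethyl)-11,12-O-isopropylidene derivative of 34, via C7 N-(trichloroacetyl)carbamate 32 (not isolated)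
Conditions: Cl3CC(O)NCO, CH2Cl2, 0 °C; then K2CO3 (cat.), MeOH, rt
Reagents that add atoms: trichloroacetyl isocyanate O=C=NC(=O)C(Cl)(Cl)Cl
Why: Carbamoylation of the only free hydroxyl (C7) by addition to the acyl isocyanate, followed by methanolysis of the trichloroacetyl group.

Step 24
Reactants: 33 18,21-di-O-(methoxymethyl)-11,12-O-isopropylidene derivative of 34
Product: 34 target CNP0523404.1
Conditions: TsOH·H2O (0.5 equiv), MeOH, 0 °C → rt, argon
Reagents that add atoms: none
Why: Acid-catalysed transacetalisation to methanol removes both aryl MOM ethers and the acetonide in one operation, under conditions chosen to be mild for the allylic carbamate and the benzylic ether, with the hydroquinone kept under argon.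

## Compound list

1 | 4-hydroxybenzaldehyde | O=Cc1ccc(O)cc1 | starting material
2 | 3,5-dibromo-4-hydroxybenzaldehyde | O=Cc1cc(Br)c(O)c(Br)c1 | intermediate
3 | 3,5-dibromo-4-hydroxyphenyl formate | O=COc1cc(Br)c(O)c(Br)c1 | intermediate
4 | 2,6-dibromobenzene-1,4-diol | Oc1cc(Br)c(O)c(Br)c1 | intermediate
5 | 1,3-dibromo-2,5-bis(methoxymethoxy)benzene | COCOc1cc(Br)c(OCOC)c(Br)c1 | intermediate
6 | (E)-1-bromoprop-1-ene | C/C=C/Br | starting material
7 | (E)-but-2-enal | C/C=C/C=O | starting material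
8 | (E)-prop-1-enyllithium | C/C=C/[Li] | intermediate
9 | (2E,5E)-hepta-2,5-dien-4-ol | C/C=C/C(O)/C=C/C | intermediate
10 | (1S,2E)-1-[(2S,3S)-3-methyloxiran-2-yl]but-2-en-1-ol | C/C=C/[C@H](O)[C@@H]1O[C@H]1C | intermediate
11 | (1S,2E)-1-[(2R,3S)-3-methyloxiran-2-yl]but-2-en-1-yl 2-methylprop-2-enoate | C/C=C/[C@H](OC(=O)C(C)=C)[C@@H]1O[C@H]1C | intermediate
12 | (5S)-3-methyl-5-[(2R,3S)-3-methyloxiran-2-yl]furan-2(5H)-one | CC1=C[C@H](OC1=O)[C@@H]2O[C@H]2C | intermediate
13 | (3S,5S)-3-methyl-5-[(2R,3S)-3-methyloxiran-2-yl]oxolan-2-one | C[C@H]1C[C@H](OC1=O)[C@@H]2O[C@H]2C | intermediate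
14 | [3-bromo-2,5-bis(methoxymethoxy)phenyl]lithium | COCOc1cc(Br)c(OCOC)c([Li])c1 | intermediate
15 | (2S,4S)-1-[3-bromo-2,5-bis(methoxymethoxy)phenyl]-4-hydroxy-2-methyl-4-[(2S,3S)-3-methyloxiran-2-yl]butan-1-one | COCOc1cc(Br)c(OCOC)c(c1)C(=O)[C@@H](C)C[C@H](O)[C@@H]2O[C@H]2C | intermediate
16 | (1R,2S,4S)-1-[3-bromo-2,5-bis(methoxymethoxy)phenyl]-2-methyl-4-[(2S,3S)-3-methyloxiran-2-yl]butane-1,4-diol | COCOc1cc(Br)c(OCOC)c(c1)[C@H](O)[C@@H](C)C[C@H](O)[C@@H]2O[C@H]2C | intermediate
17 | (1R,2S,4S,5R,6S)-1-[3-bromo-2,5-bis(methoxymethoxy)phenyl]-2,6-dimethylnon-7-yne-1,4,5-triol | COCOc1cc(Br)c(OCOC)c(c1)[C@H](O)[C@@H](C)C[C@H](O)[C@H](O)[C@@H](C)C#CC | intermediate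
18 | (1R,2S)-1-[3-bromo-2,5-bis(methoxymethoxy)phenyl]-3-{(4S,5R)-2,2-dimethyl-5-[(2S)-pent-3-yn-2-yl]-1,3-dioxolan-4-yl}-2-methylpropan-1-ol | COCOc1cc(Br)c(OCOC)c(c1)[C@H](O)[C@@H](C)C[C@@H]2OC(C)(C)O[C@@H]2[C@@H](C)C#CC | intermediate
19 | 1-bromo-3-[(1R,2S)-3-{(4S,5R)-2,2-dimethyl-5-[(2S)-pent-3-yn-2-yl]-1,3-dioxolan-4-yl}-1-methoxy-2-methylpropyl]-2,5-bis(methoxymethoxy)benzene | COCOc1cc(Br)c(OCOC)c(c1)[C@H](OC)[C@@H](C)C[C@@H]2OC(C)(C)O[C@@H]2[C@@H](C)C#CC | intermediate
20 | 2-vinyloxirane (racemic) | C=CC1CO1 | starting material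
21 | (2S)-2-methoxybut-3-en-1-ol | CO[C@H](CO)C=C | intermediate
22 | (2S)-2-methoxybut-3-en-1-yl prop-2-enoate | CO[C@H](COC(=O)C=C)C=C | intermediate
23 | (5S)-5-methoxy-5,6-dihydro-2H-pyran-2-one | CO[C@@H]1COC(=O)C=C1 | intermediate
24 | (5S)-5-methoxy-5,6-dihydro-2H-pyran-2-ol (anomeric mixture) | CO[C@@H]1COC(O)C=C1 | intermediate
25 | ethyl (2E,4Z,6S)-7-hydroxy-6-methoxy-2-methylhepta-2,4-dienoate | CO[C@H](CO)/C=C\C=C(/C)C(=O)OCC | intermediate
26 | ethyl (2E,4Z,6S)-6-methoxy-2-methyl-7-oxohepta-2,4-dienoate | CO[C@H](C=O)/C=C\C=C(/C)C(=O)OCC | intermediate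
27 | (E)-C8-alkenylzirconocene chloride from 19 (Cp2ZrCl on C8, H on C9) | COCOc1cc(Br)c(OCOC)c(c1)[C@H](OC)[C@@H](C)C[C@@H]2OC(C)(C)O[C@@H]2[C@@H](C)/C=C(\C)[Zr](Cl)(C3C=CC=C3)C4C=CC=C4 | intermediate
28 | (E)-C8-alkenyl(methyl)zinc from 27 | COCOc1cc(Br)c(OCOC)c(c1)[C@H](OC)[C@@H](C)C[C@@H]2OC(C)(C)O[C@@H]2[C@@H](C)/C=C(\C)[Zn]C | intermediate
29 | ethyl (2E,4Z,6S,7S,8E,10S)-10-{(4R,5S)-5-[(2S,3R)-3-[3-bromo-2,5-bis(methoxymethoxy)phenyl]-3-methoxy-2-methylpropyl]-2,2-dimethyl-1,3-dioxolan-4-yl}-7-hydroxy-6-methoxy-2,8-dimethylundeca-2,4,8-trienoate | COCOc1cc(Br)c(OCOC)c(c1)[C@H](OC)[C@@H](C)C[C@@H]2OC(C)(C)O[C@@H]2[C@@H](C)/C=C(\C)[C@H](O)[C@@H](OC)/C=C\C=C(/C)C(=O)OCC | intermediate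
30 | primary amide corresponding to 29 (undeca-2,4,8-trienamide, same substituents and descriptors) | COCOc1cc(Br)c(OCOC)c(c1)[C@H](OC)[C@@H](C)C[C@@H]2OC(C)(C)O[C@@H]2[C@@H](C)/C=C(\C)[C@H](O)[C@@H](OC)/C=C\C=C(/C)C(N)=O | intermediate
31 | 7-O-decarbamoyl-18,21-di-O-(methoxymethyl)-11,12-O-isopropylidene derivative of 34 | CO[C@H]1/C=C\C=C(/C)C(=O)Nc2cc(OCOC)cc(c2OCOC)[C@H](OC)[C@@H](C)C[C@@H]3OC(C)(C)O[C@@H]3[C@@H](C)/C=C(\C)[C@@H]1O | intermediate
32 | 7-O-[N-(trichloroacetyl)carbamoyl] derivative of 31 | CO[C@H]1/C=C\C=C(/C)C(=O)Nc2cc(OCOC)cc(c2OCOC)[C@H](OC)[C@@H](C)C[C@@H]3OC(C)(C)O[C@@H]3[C@@H](C)/C=C(\C)[C@@H]1OC(=O)NC(=O)C(Cl)(Cl)Cl | intermediate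
33 | 18,21-di-O-(methoxymethyl)-11,12-O-isopropylidene derivative of 34 | CO[C@H]1/C=C\C=C(/C)C(=O)Nc2cc(OCOC)cc(c2OCOC)[C@H](OC)[C@@H](C)C[C@@H]3OC(C)(C)O[C@@H]3[C@@H](C)/C=C(\C)[C@@H]1OC(N)=O | intermediate
34 | CNP0523404.1 (6S,7S,10S,11R,12S,14S,15R; 2E,4Z,8E; 6,15-dimethoxy; 11,12-diol; 7-O-carbamate; 18,21-dihydroxy arene) | CO[C@H]1/C=C\C=C(/C)C(=O)Nc2cc(O)cc(c2O)[C@H](OC)[C@@H](C)C[C@H](O)[C@H](O)[C@@H](C)/C=C(\C)[C@@H]1OC(N)=O | target

## Step count and risks

Total step count: 24. Longest linear sequence: 15 steps (steps 4–13 and 20–24, from 6 and 7 to 34).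

The three steps most likely to fail:

Step 10. The CBS reduction works against the substrate's Felkin–Anh preference on an α-branched, ortho-substituted aryl ketone that also equilibrates with its cyclic hemiketal, so the C15 ratio may be poor. The fallback sets out from 13 and comes back at 16. Lactone 13 is reduced with i-Bu2AlH (CH2Cl2, −78 °C) to the lactol (3S,5S)-3-methyl-5-[(2R,3S)-3-methyloxiran-2-yl]oxolan-2-ol F1. This is treated with aryllithium 14 (2.2 equiv, THF, −78 → −20 °C): the first equivalent opens the lactol to the alkoxy aldehyde and the second adds under Felkin–Anh control (14,15-syn) to give 16 directly, bypassing 15. C15 is then set by substrate-controlled aryl addition to an aldehyde instead of by reagent-controlled hydride delivery to a ketone.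

Step 20. The hydrozirconation must be regioselective, chelation control by zinc may be modest, and aldehyde 26 is sensitive. The fallback sets out from 19 and comes back at 29. Hydrozirconation of 19 (via 27) followed by I2 gives the (E)-vinyl iodide F2. Nozaki–Hiyama–Kishi coupling of F2 with 26 (CrCl2, NiCl2 cat., DMSO) gives 29 mixed with its C7 epimer F3. The mixture is oxidised with Dess–Martin periodinane to the enone F4. Reduction with LiBH(s-Bu)3 (THF, −78 °C), under non-chelating Felkin–Anh control with the methoxy group anti to the incoming hydride, gives the 6,7-syn alcohol 29. C7 is then set by ketone reduction and not in the C–C bond-forming step.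

Step 22. The macrocyclising N-arylation takes place at a hindered ortho-alkoxy aryl bromide at 105 °C and may be slow or give oligomers. The fallback sets out from 29 and comes back at 31, so step 21 is not needed. Coupling of 29 with benzophenone imine (Pd2(dba)3, BINAP, Cs2CO3, toluene, 90 °C) gives the N-aryl benzophenone imine F5. NH2OH·HCl/NaOAc in MeOH frees the aniline F6, and LiOH (THF/MeOH/H2O) gives the amino acid F7. Macrolactamisation with BOP-Cl and i-Pr2NEt (toluene, 85 °C, high dilution) gives 31. The ring is then closed by amide-bond formation instead of C–N cross-coupling.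

## Further compounds

F1 | step 10 | (3S,5S)-3-methyl-5-[(2R,3S)-3-methyloxiran-2-yl]oxolan-2-ol | C[C@H]1C[C@H](OC1O)[C@@H]2O[C@H]2C
F2 | step 20 | (E)-C8 vinyl iodide from 19 (iodine on C8, H on C9) | COCOc1cc(Br)c(OCOC)c(c1)[C@H](OC)[C@@H](C)C[C@@H]2OC(C)(C)O[C@@H]2[C@@H](C)/C=C(\C)I
F3 | step 20 | C7 epimer of 29 (7R) | COCOc1cc(Br)c(OCOC)c(c1)[C@H](OC)[C@@H](C)C[C@@H]2OC(C)(C)O[C@@H]2[C@@H](C)/C=C(\C)[C@@H](O)[C@@H](OC)/C=C\C=C(/C)C(=O)OCC
F4 | step 20 | C7 ketone (enone) of 29 | COCOc1cc(Br)c(OCOC)c(c1)[C@H](OC)[C@@H](C)C[C@@H]2OC(C)(C)O[C@@H]2[C@@H](C)/C=C(\C)C(=O)[C@@H](OC)/C=C\C=C(/C)C(=O)OCC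
F5 | step 22 | N-(diphenylmethylidene)aniline analogue of 29 (Br replaced by N=CPh2) | COCOc1cc(N=C(c3ccccc3)c4ccccc4)c(OCOC)c(c1)[C@H](OC)[C@@H](C)C[C@@H]2OC(C)(C)O[C@@H]2[C@@H](C)/C=C(\C)[C@H](O)[C@@H](OC)/C=C\C=C(/C)C(=O)OCC
F6 | step 22 | aniline analogue of 29 (Br replaced by NH2) | COCOc1cc(N)c(OCOC)c(c1)[C@H](OC)[C@@H](C)C[C@@H]2OC(C)(C)O[C@@H]2[C@@H](C)/C=C(\C)[C@H](O)[C@@H](OC)/C=C\C=C(/C)C(=O)OCC
F7 | step 22 | seco amino acid (F6 with the ethyl ester hydrolysed) | COCOc1cc(N)c(OCOC)c(c1)[C@H](OC)[C@@H](C)C[C@@H]2OC(C)(C)O[C@@H]2[C@@H](C)/C=C(\C)[C@H](O)[C@@H](OC)/C=C\C=C(/C)C(=O)O
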